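The tricosyl chain is cut between its first and second carbon, because the ring-side carbon is propargylic in disguise: C3 and the unsubstituted C4–H of the pyrrole ring are the two carbons of a terminal alkyne. In the key step 1-bromodocosane (1) alkylates the dianion of propyne (2), 1,3-dilithiopropyne (3), at its sp3 carbanion; this forms the CH2–CH2 bond and, after protonation of the acetylide (4), leaves pentacos-1-yne (5). A silver-catalysed formal [3+2] cycloaddition with methyl isocyanoacetate (6) then adds N1, C2 with its ester, and C5 across the alkyne to give the target.

Key step: step 1

Remark on the chemistry: the target has no stereocentre and no stereogenic double bond, so no stereocontrol is needed. The transient 2H-pyrrole 8 is racemic and its stereocentre disappears on tautomerisation.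

Step 1
Reactants: 1 1-bromodocosane; 2 propyne
Product: 5 pentacos-1-yne, via 1,3-dilithiopropyne 3 (not isolated), via lithium pentacos-1-yn-1-ide 4 (not isolated)
Conditions: 2 (1.5 equiv), n-BuLi (3.0 equiv), TMEDA, Et2O–hexane, −78 → 0 °C; then 1 in THF, 0 °C → rt; then H2O
Reagents that add atoms: none
Why: n-BuLi removes first the acetylenic and then, with TMEDA, a propargylic proton of 2, and the sp3 carbanion of dianion 3 displaces bromide from 1 in an SN2 reaction, so that the new bond joins C1 of the docosyl chain to the future ring-bound CH2 and the product is held as the acetylide 4 until the aqueous quench. The closest known reaction type is the alkylation of 1,3-dilithiopropyne (a propargyl dianion) with primary alkyl bromides, a standard three-carbon homologation to terminal alkynes. No ring is closed and no stereocentre is formed. The step needs site selectivity for the propargylic carbon over the acetylide carbon and over allenic attack, which the dianion should secure because its sp3 carbanion is by far the more nucleophilic centre and the second lithium occupies C1; it also needs substitution to outrun E2, which the unbranched primary bromide favours. Because 4 stays lithiated until the quench, the triple bond should not migrate under the basic conditions.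

Step 2
Reactants: 5 pentacos-1-yne; 6 methyl isocyanoacetate
Product: 9 methyl 3-tricosyl-1H-pyrrole-2-carboxylate, via silver pentacos-1-yn-1-ide 7 (not isolated), via methyl 3-tricosyl-2H-pyrrole-2-carboxylate 8 (not isolated)
Conditions: 6 (1.5 equiv), Ag2CO3 (10 mol%), 1,4-dioxane, 80 °C
Reagents that add atoms: none
Why: Silver-catalysed isocyanide–alkyne formal [3+2] cycloaddition: the silver acetylide 7 takes up the isocyanide carbon of 6 at its terminal carbon, the α-carbon of the isocyanoacetate then closes 5-endo-dig onto the internal alkyne carbon, and protodemetalation to 8 followed by a 1,5-hydrogen shift should give the aromatic 1H-pyrrole with the ester at C2 and the chain at C3, every atom of 5 and 6 ending up in 9.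

Compound list
1 | 1-bromodocosane | CCCCCCCCCCCCCCCCCCCCCCBr | starting material
2 | propyne | CC#C | starting material
3 | 1,3-dilithiopropyne | [Li]CC#C[Li] | intermediate
4 | lithium pentacos-1-yn-1-ide | CCCCCCCCCCCCCCCCCCCCCCCC#C[Li] | intermediate
5 | pentacos-1-yne | CCCCCCCCCCCCCCCCCCCCCCCC#C | intermediate
6 | methyl isocyanoacetate | [C-]#[N+]CC(=O)OC | starting material
7 | silver pentacos-1-yn-1-ide | CCCCCCCCCCCCCCCCCCCCCCCC#C[Ag] | intermediate
8 | methyl 3-tricosyl-2H-pyrrole-2-carboxylate (racemic, transient) | CCCCCCCCCCCCCCCCCCCCCCCC1=CC=NC1C(=O)OC | intermediate
9 | methyl 3-tricosyl-1H-pyrrole-2-carboxylate | CCCCCCCCCCCCCCCCCCCCCCCc1cc[nH]c1C(=O)OC | target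

Total step count: 2
Longest linear sequence: 2 steps (1 → 5 → 9)

Steps most likely to fail (the route has only two steps, so both are ranked):

1. Step 2. The unactivated, waxy alkyl alkyne may be engaged only slowly by the silver catalyst. Silver-promoted self-condensation of the isocyanide and reduction of the catalyst to silver metal could then outrun the cycloaddition, and the long chain may limit solubility. The fallback sets out from 5 and comes back at 9, replacing the cycloaddition by a condensation in which C3 is a ketone carbon. Gold(I)- or mercury(II)-catalysed Markovnikov hydration of 5 in aqueous dioxane should give pentacosan-2-one F1. Condensation with N,N-dimethylformamide dimethyl acetal (neat, 110 °C) at the less hindered methyl group should give (E)-1-(dimethylamino)hexacos-1-en-3-one F2. Amine exchange with glycine methyl ester hydrochloride in MeOH should give methyl N-[(Z)-3-oxohexacos-1-en-1-yl]glycinate F3. NaOMe in MeOH at reflux should then close the ring by intramolecular aldol-type condensation of the glycinate α-carbon onto the ketone, and dehydration gives 9; methoxide cannot scramble the methyl ester.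

2. Step 1. E2 elimination of the primary bromide by the strongly basic dianion may compete. Incomplete propargylic lithiation would leave propynyllithium, which alkylates at the acetylide carbon and gives the internal 2-alkyne. The fallback sets out from 1 and comes back at 5, replacing the unprotected dianion by a silyl-masked monoanion with a separate unmasking step. Commercial 1-(trimethylsilyl)propyne would be lithiated at its methyl group (n-BuLi, TMEDA, THF, −78 → −20 °C) to 3-lithio-1-(trimethylsilyl)prop-1-yne F4. Its single, less basic carbanion should be alkylated by 1 at the propargylic carbon to give trimethyl(pentacos-1-yn-1-yl)silane F5. K2CO3 in MeOH–THF at rt should then remove the silyl group and return 5.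

Further compounds
F1 | step 2 | pentacosan-2-one | CCCCCCCCCCCCCCCCCCCCCCCC(C)=O
F2 | step 2 | (E)-1-(dimethylamino)hexacos-1-en-3-one | CCCCCCCCCCCCCCCCCCCCCCCC(=O)/C=C/N(C)C
F3 | step 2 | methyl N-[(Z)-3-oxohexacos-1-en-1-yl]glycinate | CCCCCCCCCCCCCCCCCCCCCCCC(=O)/C=C\NCC(=O)OC
F4 | step 1 | 3-lithio-1-(trimethylsilyl)prop-1-yne | [Li]CC#C[Si](C)(C)C
F5 | step 1 | trimethyl(pentacos-1-yn-1-yl)silane | CCCCCCCCCCCCCCCCCCCCCCCC#C[Si](C)(C)C
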